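**Retrosynthetic overview**

- Target 18 comes from benzyl ether 17 and this from phenol alcohol 16 by Mitsunobu closure of O1–C2; the C7 hydroxyl is carried as a benzyl ether.
- 16 comes from lactol 15, which is cut at C3–C4 and O1–C2 into sulfone 7 and aldehyde 12. The strategy rests on this feature: O1 on C8a and the C4 methylene on C4a of benzo ring A are a latent ortho-quinone methide, and C3 is the α-carbon of an arylacetaldehyde carrying tetramethoxyphenyl ring B.
- 7 comes from 2-methoxyresorcinol (formylation, 4-O-benzylation, reduction, sulfinate substitution); 12 comes from 1,2,3,4-tetramethoxybenzene (formylation, methoxymethylene Wittig, hydrolysis).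
- Ring order: rings A and B are bought as arenes; pyran ring C is closed as the lactol in the key step, opened by reduction and closed again by etherification.

Key step: step 8

Remark on the chemistry: the target is the 3S isoflavan. The (S)-diphenylprolinol silyl ether is assigned to the 3S series by carrying over its established sense of induction in enamine Michael additions (attack on the Si face of the E-enamine; the descriptor is S here because ring B outranks the new benzylic CH2). Should the assay at 16 show the opposite sense, the (R)-catalyst is used in an otherwise unchanged route.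

**Route**

Step 1
Reactants: 1 2-methoxyresorcinol
Product: 3 2,4-dihydroxy-3-methoxybenzaldehyde, via iminium chloride 2 (not isolated)
Conditions: POCl3, DMF, MeCN, −15 °C to rt; then H2O, 50 °C
Reagents that add atoms: N,N-dimethylformamide, CN(C)C=O; water, O
Why: Vilsmeier–Haack formylation, in which the chloroiminium ion attacks the ring carbon ortho to one hydroxyl and para to the other (the two such positions of 1 are equivalent), the deactivating iminium group of 2 prevents a second formylation, and water hydrolyses 2 to the aldehyde.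

Step 2
Reactants: 3 2,4-dihydroxy-3-methoxybenzaldehyde
Product: 4 4-(benzyloxy)-2-hydroxy-3-methoxybenzaldehyde
Conditions: BnBr (1.05 equiv), NaHCO3, MeCN, 70 °C
Reagents that add atoms: benzyl bromide, BrCc1ccccc1
Why: Williamson etherification made regioselective by acidity, since the C4 hydroxyl is para to the formyl group and free whereas the C2 hydroxyl is held in a hydrogen bond to the carbonyl, so the weak base should ionise and benzylate only the former.

Step 3
Reactants: 4 4-(benzyloxy)-2-hydroxy-3-methoxybenzaldehyde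
Product: 5 3-(benzyloxy)-6-(hydroxymethyl)-2-methoxyphenol
Conditions: NaBH4, MeOH/THF, 0 °C; aq. NH4Cl
Reagents that add atoms: none
Why: Borohydride reduction of an aryl aldehyde to the benzylic alcohol, which leaves the benzyl ether and the free phenol untouched.

Step 4
Reactants: 5 3-(benzyloxy)-6-(hydroxymethyl)-2-methoxyphenol; 6 sodium p-toluenesulfinate
Product: 7 3-(benzyloxy)-2-methoxy-6-[(4-methylbenzenesulfonyl)methyl]phenol
Conditions: 6 (2 equiv), HCO2H/H2O/THF, rt
Reagents that add atoms: none
Why: Acid-promoted SN1-type substitution, in which the benzylic alcohol flanked by an ortho hydroxyl and a para benzyloxy group ionises readily to a quinone-methide-like cation that the sulfinate captures at sulfur, the excess of sulfinate outcompeting arene nucleophiles.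

Step 5
Reactants: 8 1,2,3,4-tetramethoxybenzene
Product: 10 2,3,4,5-tetramethoxybenzaldehyde, via chloro ether 9 (not isolated)
Conditions: Cl2CHOMe, TiCl4, CH2Cl2, −10 to 0 °C; then ice-water
Reagents that add atoms: dichloromethyl methyl ether, COC(Cl)Cl; water, O
Why: Rieche formylation, in which the TiCl4-activated dichloromethyl methyl ether substitutes the electron-rich arene at one of its two equivalent free positions to give 9, which the aqueous work-up hydrolyses to the aldehyde.

Step 6
Reactants: 10 2,3,4,5-tetramethoxybenzaldehyde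
Product: 11 1-(2-methoxyethenyl)-2,3,4,5-tetramethoxybenzene (E/Z mixture)
Conditions: Ph3P(CH2OMe)Cl, KOtBu, THF, 0 °C to rt
Reagents that add atoms: (methoxymethyl)triphenylphosphonium chloride, COC[P+](c1ccccc1)(c1ccccc1)c1ccccc1.[Cl-]
Why: Wittig one-carbon homologation with (methoxymethylidene)triphenylphosphorane gives the enol ether, whose double-bond geometry is irrelevant because both isomers hydrolyse to the same aldehyde.

Step 7
Reactants: 11 1-(2-methoxyethenyl)-2,3,4,5-tetramethoxybenzene
Product: 12 2-(2,3,4,5-tetramethoxyphenyl)acetaldehyde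
Conditions: 2 M aq. HCl, THF, rt to 40 °C, under N2; used at once
Reagents that add atoms: water, O
Why: Acid-catalysed enol ether hydrolysis (C-protonation to the oxocarbenium ion, addition of water, loss of methanol) unmasks the arylacetaldehyde, which is carried on directly to limit self-aldol condensation.

Step 8
Reactants: 7 3-(benzyloxy)-2-methoxy-6-[(4-methylbenzenesulfonyl)methyl]phenol; 12 2-(2,3,4,5-tetramethoxyphenyl)acetaldehyde
Product: 15 (3S)-7-(benzyloxy)-8-methoxy-3-(2,3,4,5-tetramethoxyphenyl)chroman-2-ol (mixture of C2 anomers), via ortho-quinone methide 13 (not isolated), via enamine 14 (not isolated)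
Conditions: (S)-2-[diphenyl(trimethylsilyloxy)methyl]pyrrolidine (20 mol %), Na2CO3 (1.5 equiv), 12 (1.5 equiv), CH2Cl2, 0 °C to rt
Reagents that add atoms: none
Why: Na2CO3 deprotonates the phenol of 7 and the phenoxide expels p-toluenesulfinate in a 1,4-elimination that releases ortho-quinone methide 13 slowly, while 12 condenses with the pyrrolidine catalyst to E-enamine 14; the enamine α-carbon adds to the exocyclic CH2 of 13 to form C3–C4 with rearomatisation of ring A, and the resulting phenoxide attacks the iminium (or, after hydrolysis, the aldehyde) carbon to form O1–C2. The closest known reaction type is the diarylprolinol silyl ether catalysed Michael addition and hemiacetalisation (formal [4+2]) of enolisable aldehydes with ortho-quinone methides generated in situ from 2-(sulfonylalkyl)phenols. Ring C closes in a 6-exo-trig mode, the C=N+ or C=O bond lying outside the new six-membered ring. C3 is set by the catalyst, whose CPh2(OTMS) group shields one face of the s-trans E-enamine so that 13 approaches the open Si face, which corresponds to 3S; C2 forms as an anomeric mixture and is removed in step 9. The step needs enamine face selectivity and cross-coupling in preference to self-condensation of 13; the latter is supported by the slow heterogeneous release of 13, by the C7 benzyloxy group para to the methide carbon, which tempers the electrophile, and by the excess of 12, which holds the amine as enamine. Closure to the lactol takes the α-aryl aldehyde out of reach of enolisation and so protects C3.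

Step 9
Reactants: 15 (3S)-7-(benzyloxy)-8-methoxy-3-(2,3,4,5-tetramethoxyphenyl)chroman-2-ol
Product: 16 3-(benzyloxy)-6-[(2S)-3-hydroxy-2-(2,3,4,5-tetramethoxyphenyl)propyl]-2-methoxyphenol
Conditions: NaBH4, MeOH/CH2Cl2, −10 to 0 °C, on crude 15 directly after filtration of the step 8 mixture
Reagents that add atoms: none
Why: The lactol is in equilibrium with its open hydroxy aldehyde, which NaBH4 should reduce faster than it enolises at low temperature, so the ring opens to the phenol alcohol with C3 untouched (the descriptor stays S because CH2OH still outranks ring B and the benzylic CH2).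

Step 10
Reactants: 16 3-(benzyloxy)-6-[(2S)-3-hydroxy-2-(2,3,4,5-tetramethoxyphenyl)propyl]-2-methoxyphenol
Product: 17 (3S)-7-(benzyloxy)-8-methoxy-3-(2,3,4,5-tetramethoxyphenyl)chromane
Conditions: PPh3, DIAD, THF, 0 °C to rt
Reagents that add atoms: none
Why: Intramolecular Mitsunobu etherification, in which the primary alcohol is activated as its alkoxyphosphonium salt and displaced by the only free phenol in a 6-exo-tet closure that does not involve the C3 stereocentre.

Step 11
Reactants: 17 (3S)-7-(benzyloxy)-8-methoxy-3-(2,3,4,5-tetramethoxyphenyl)chromane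
Product: 18 (3S)-8-methoxy-3-(2,3,4,5-tetramethoxyphenyl)chroman-7-ol
Conditions: H2 (1 atm), 10% Pd/C, EtOAc/MeOH, rt
Reagents that add atoms: none
Why: Catalytic hydrogenolysis cleaves the O-benzyl ether to the phenol and toluene, while the aryl methyl ethers, the non-benzylic C2–O bond of the chroman and the C3 stereocentre are inert.

**Compound list**

1 | 2-methoxyresorcinol (2-methoxybenzene-1,3-diol) | COc1c(O)cccc1O | starting material
2 | [(2,4-dihydroxy-3-methoxyphenyl)methylidene]dimethylammonium chloride | C[N+](C)=Cc1ccc(O)c(OC)c1O.[Cl-] | intermediate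
3 | 2,4-dihydroxy-3-methoxybenzaldehyde | COc1c(O)ccc(C=O)c1O | intermediate
4 | 4-(benzyloxy)-2-hydroxy-3-methoxybenzaldehyde | COc1c(OCc2ccccc2)ccc(C=O)c1O | intermediate
5 | 3-(benzyloxy)-6-(hydroxymethyl)-2-methoxyphenol | COc1c(OCc2ccccc2)ccc(CO)c1O | intermediate
6 | sodium p-toluenesulfinate | Cc1ccc(S(=O)[O-])cc1.[Na+] | starting material
7 | 3-(benzyloxy)-2-methoxy-6-[(4-methylbenzenesulfonyl)methyl]phenol | COc1c(O)c(CS(=O)(=O)c2ccc(C)cc2)ccc1OCc1ccccc1 | intermediate
8 | 1,2,3,4-tetramethoxybenzene | COc1ccc(OC)c(OC)c1OC | starting material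
9 | 1-[chloro(methoxy)methyl]-2,3,4,5-tetramethoxybenzene | COC(Cl)c1cc(OC)c(OC)c(OC)c1OC | intermediate
10 | 2,3,4,5-tetramethoxybenzaldehyde | COc1cc(C=O)c(OC)c(OC)c1OC | intermediate
11 | 1-(2-methoxyethenyl)-2,3,4,5-tetramethoxybenzene (E/Z mixture) | COC=Cc1cc(OC)c(OC)c(OC)c1OC | intermediate
12 | 2-(2,3,4,5-tetramethoxyphenyl)acetaldehyde | COc1cc(CC=O)c(OC)c(OC)c1OC | intermediate
13 | 3-(benzyloxy)-2-methoxy-6-methylidenecyclohexa-2,4-dien-1-one (ortho-quinone methide of ring A) | C=C1C=CC(OCc2ccccc2)=C(OC)C1=O | intermediate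
14 | (2S)-2-[diphenyl(trimethylsilyloxy)methyl]-1-[(E)-2-(2,3,4,5-tetramethoxyphenyl)ethenyl]pyrrolidine (enamine of 12) | COc1cc(/C=C/N2CCC[C@H]2C(c2ccccc2)(c2ccccc2)O[Si](C)(C)C)c(OC)c(OC)c1OC | intermediate
15 | (3S)-7-(benzyloxy)-8-methoxy-3-(2,3,4,5-tetramethoxyphenyl)chroman-2-ol (C2 anomers) | COc1cc([C@H]2C(O)Oc3c(ccc(OCc4ccccc4)c3OC)C2)c(OC)c(OC)c1OC | intermediate
16 | 3-(benzyloxy)-6-[(2S)-3-hydroxy-2-(2,3,4,5-tetramethoxyphenyl)propyl]-2-methoxyphenol | COc1cc([C@@H](CO)Cc2ccc(OCc3ccccc3)c(OC)c2O)c(OC)c(OC)c1OC | intermediate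
17 | (3S)-7-(benzyloxy)-8-methoxy-3-(2,3,4,5-tetramethoxyphenyl)chromane | COc1cc([C@H]2COc3c(ccc(OCc4ccccc4)c3OC)C2)c(OC)c(OC)c1OC | intermediate
18 | (3S)-8-methoxy-3-(2,3,4,5-tetramethoxyphenyl)chroman-7-ol | COc1cc([C@H]2COc3c(ccc(O)c3OC)C2)c(OC)c(OC)c1OC | target

**Step count**

Total: 11 steps. Longest linear sequence: 8 steps (steps 1 to 4 and 8 to 11); the aldehyde arm (steps 5 to 7) converges at step 8.

**Steps most likely to fail, with fallbacks**

Step 8. The methide carries no substituent on its exocyclic carbon and may condense with itself or alkylate the catalyst nitrogen faster than the enamine captures it. The C3 configuration may also erode if the opened lactol re-forms an enamine. The fallback is an oxazolidinone auxiliary alkylation, which sets out from 12 and 4 and returns to the route at 16.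
- Aldehyde 12 is oxidised (NaClO2, NaH2PO4, 2-methyl-2-butene, t-BuOH/H2O) to 2-(2,3,4,5-tetramethoxyphenyl)acetic acid F1.
- F1 is coupled through its pivaloyl mixed anhydride (PivCl, Et3N, LiCl, THF) with (S)-4-benzyl-2-oxazolidinone to (4S)-4-benzyl-3-[2-(2,3,4,5-tetramethoxyphenyl)acetyl]-1,3-oxazolidin-2-one F2.
- In parallel, aldehyde 4 is protected (MOMCl, i-Pr2NEt, CH2Cl2) as 4-(benzyloxy)-3-methoxy-2-(methoxymethoxy)benzaldehyde F3.
- F3 is reduced (NaBH4, MeOH) to [4-(benzyloxy)-3-methoxy-2-(methoxymethoxy)phenyl]methanol F4.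
- F4 is brominated (CBr4, PPh3, CH2Cl2, 0 °C) to 1-(benzyloxy)-4-(bromomethyl)-2-methoxy-3-(methoxymethoxy)benzene F5.
- The sodium Z-enolate of F2 (NaHMDS, THF, −78 °C) should be alkylated by F5 on the face away from the auxiliary benzyl group, giving (4S)-4-benzyl-3-[(2S)-3-[4-(benzyloxy)-3-methoxy-2-(methoxymethoxy)phenyl]-2-(2,3,4,5-tetramethoxyphenyl)propanoyl]-1,3-oxazolidin-2-one F6.
- LiBH4 (THF, MeOH, 0 °C) removes the auxiliary to give (2S)-3-[4-(benzyloxy)-3-methoxy-2-(methoxymethoxy)phenyl]-2-(2,3,4,5-tetramethoxyphenyl)propan-1-ol F7.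
- HCl in MeOH cleaves the MOM ether to give 16, from which steps 10 and 11 follow.

Step 4. The very electron-rich benzylic alcohol may ionise and undergo Friedel–Crafts oligomerisation before the sulfinate captures it. The fallback avoids acid, sets out from 4 and returns at 7, replacing steps 3 and 4.
- Aldehyde 4 undergoes reductive amination (Me2NH, NaBH(OAc)3, 1,2-dichloroethane) to the Mannich base 3-(benzyloxy)-6-[(dimethylamino)methyl]-2-methoxyphenol F8.
- MeI in acetone quaternises F8 at nitrogen to [4-(benzyloxy)-2-hydroxy-3-methoxyphenyl]methyl-trimethylammonium iodide F9.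
- Warming F9 with sulfinate 6 in DMF (60 °C) should release the methide by loss of trimethylamine; the sulfinate then adds to it to give 7.

Step 7. The electron-rich arylacetaldehyde may undergo acid-promoted aldol self-condensation or oligomerisation during the enol ether hydrolysis. The fallback forms the aldehyde under non-acidic conditions, sets out from 10 and returns at 12, replacing steps 6 and 7.
- Aldehyde 10 is methylenated (Ph3PCH3Br, KOtBu, THF) to 1-ethenyl-2,3,4,5-tetramethoxybenzene F10.
- F10 is hydroborated with 9-BBN and oxidised (NaOH, H2O2) to 2-(2,3,4,5-tetramethoxyphenyl)ethanol F11.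
- F11 is oxidised with Dess–Martin periodinane (NaHCO3, CH2Cl2, 0 °C) to 12, which is taken directly into step 8.

**Further compounds**

F1 | step 8 | 2-(2,3,4,5-tetramethoxyphenyl)acetic acid | COc1cc(CC(=O)O)c(OC)c(OC)c1OC
F2 | step 8 | (4S)-4-benzyl-3-[2-(2,3,4,5-tetramethoxyphenyl)acetyl]-1,3-oxazolidin-2-one | COc1cc(CC(=O)N2C(=O)OC[C@@H]2Cc2ccccc2)c(OC)c(OC)c1OC
F3 | step 8 | 4-(benzyloxy)-3-methoxy-2-(methoxymethoxy)benzaldehyde | COCOc1c(C=O)ccc(OCc2ccccc2)c1OC
F4 | step 8 | [4-(benzyloxy)-3-methoxy-2-(methoxymethoxy)phenyl]methanol | COCOc1c(CO)ccc(OCc2ccccc2)c1OC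
F5 | step 8 | 1-(benzyloxy)-4-(bromomethyl)-2-methoxy-3-(methoxymethoxy)benzene | COCOc1c(CBr)ccc(OCc2ccccc2)c1OC
F6 | step 8 | (4S)-4-benzyl-3-[(2S)-3-[4-(benzyloxy)-3-methoxy-2-(methoxymethoxy)phenyl]-2-(2,3,4,5-tetramethoxyphenyl)propanoyl]-1,3-oxazolidin-2-one | COCOc1c(C[C@H](C(=O)N2C(=O)OC[C@@H]2Cc2ccccc2)c2cc(OC)c(OC)c(OC)c2OC)ccc(OCc2ccccc2)c1OC
F7 | step 8 | (2S)-3-[4-(benzyloxy)-3-methoxy-2-(methoxymethoxy)phenyl]-2-(2,3,4,5-tetramethoxyphenyl)propan-1-ol | COCOc1c(C[C@H](CO)c2cc(OC)c(OC)c(OC)c2OC)ccc(OCc2ccccc2)c1OC
F8 | step 4 | 3-(benzyloxy)-6-[(dimethylamino)methyl]-2-methoxyphenol | CN(C)Cc1ccc(OCc2ccccc2)c(OC)c1O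
F9 | step 4 | [4-(benzyloxy)-2-hydroxy-3-methoxyphenyl]methyl-trimethylammonium iodide | C[N+](C)(C)Cc1ccc(OCc2ccccc2)c(OC)c1O.[I-]
F10 | step 7 | 1-ethenyl-2,3,4,5-tetramethoxybenzene | C=Cc1cc(OC)c(OC)c(OC)c1OC
F11 | step 7 | 2-(2,3,4,5-tetramethoxyphenyl)ethanol | OCCc1cc(OC)c(OC)c(OC)c1OC
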